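## Structural features

The target is an olivil-type tetrahydrofuran (O1, C2–C5) in which C2 carries ring B, C3 carries CH2OH, C4 is a fully substituted carbinol carbon bearing OH and the 4-hydroxy-3-methoxybenzyl group of ring A, and C5 is CH2. The phenol oxygen of ring B is the ether oxygen on C8 of a guaiacylglycerol chain (C7 benzylic carbinol on ring C, C8, C9H2OH), an 8-O-4′ link. Three stereocentres are contiguous on the ring (2S,3R,4S): the C2 aryl is trans to the C3 hydroxymethyl, and the C4 hydroxyl is trans to the C3 arm and cis to the C2 aryl. Two more are adjacent in the chain (7R,8R, threo); ring B separates them from the ring centres, so they need reagent control. Fragile groups are the two electron-rich benzylic C–O bonds (C2–O1 and C7–OH), which ionise in acid and can be hydrogenolysed, the aryl ether at C8, which is cleaved once C7 ionises, and the free guaiacyl phenols, which give quinone methides with base or oxidants. The real difficulties are the quaternary carbinol C4 in defined relation to C3, and the threo aryl ether at C8 in the correct absolute sense. The key step draws on the hydroxymethyl-bearing C3 and its neighbour C4, the carbon that holds the ring A benzyl carbon: an epoxide spanning C3 and the hydroxymethyl carbon gives a C3 radical, an aryl alkyne supplies C4 and the benzylic carbon, and formation of C3–C4 closes the ring O1–C2–C3–C4–C5.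

## Logic of the disconnections

29 from 28: four O–Si bonds are cut (two aryl oxygens, the primary oxygen on the C3 arm, the tertiary oxygen on C4). Every hydroxyl that must stay masked to the end is silylated, so one buffered fluoride step finishes the synthesis and no hydrogenolysis is run on the finished molecule. The forward step must be buffered so the ring C phenoxide does not expel the C7 hydroxyl.

28 from 27, and 27 from 23 and 25: the C7–C8 bond is cut (and the C9 alcohol is traced back to an acyl imide). C7 and C8 are adjacent, both oxygenated and threo, which is the pattern of a syn glycolate aldol. This removes ring C as 25 (one step from 24) and sets both centres in one step under auxiliary control. The forward step needs a Z enolate, a closed transition state with no surplus Lewis acid, and no free hydroxyl in 23.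

23 from 18 and 22, and 22 from 19 and 20: the aryl O–CH2 bond is cut. Phenoxide substitution at a primary α-halo carbonyl is dependable and avoids substitution at the hindered secondary C8. Only one phenol may be free in 18, and the base must spare the silyl ethers and the imide.

18 from 17, and 17 from 16: the ring B O–benzyl bond and the O–Si bond at C4 are reinstated. Ring B carries the only benzyl ether, so hydrogenolysis singles it out; ring A carries a silyl ether (the reverse of the usual assignment, chosen so that the end is a single fluoride step). The tertiary hydroxyl is capped first because of the boron aldol. The hydrogenolysis must leave the C2–O1 bond intact.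

16 from 15, and 15 from 14: the benzylic C–H and the epoxide C–O bonds are cut back to the benzylidene. Epoxidation followed by hydride at the benzylic carbon is a hydration with oxygen on the ring carbon C4. The C4 centre then comes from face selection on a rigid ring. The forward steps need an oxidant that approaches anti to the C3 arm without acid, and hydride attack at the benzylic carbon only.

14 from 13: one O–Si bond. The bulky silyl group shields the face of the alkene on the side of the C3 arm and removes any hydrogen-bond direction of the oxidant.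

13 from 11: the C3–C4 bond is cut, which opens the ring. The cut leaves an epoxide at C3 and an aryl alkyne at C4, and the C2 centre in 11 controls C3. The forward step must cyclise faster than the radical is reduced.

11 from 4 and 9: the propargylic C–O bond is cut (Williamson). This gives two fragments of similar size. The alkoxide of 4 must be alkylated before it rearranges.

4 from 3, and 3 from 1 and 2: the epoxide oxygen and the C–vinyl bond are removed. A kinetic resolution with epoxidation delivers the carbinol centre and the epoxide in one step from a racemate made in one step. The tartrate enantiomer must be the one that consumes (S)-3.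

9 from 8, 8 from 6 and 7, and 6 from 5: the C–Br bond, the aryl–alkyne bond (Sonogashira) and the O–Si bond are cut. This reaches commercial materials in three standard steps.

## Other disconnections considered

Alternative 1: The cut is through C2–C3 and C4–C5, back to the aryl dioxolane A1, whose acetal carbon becomes C2. Forward, SnCl4 opens A1 to an oxocarbenium ion, the trisubstituted alkene closes C2–C3 to a six-membered cation, and a pinacol shift of C5 onto C4 contracts the ring to the 4-acetyl tetrahydrofuran A2.
- In its favour: it makes the ring, two C–C bonds and all three ring stereocentres, including the quaternary C4, in one step. A chair with the C2 aryl and the C3 arm equatorial gives the trans relation, and the shift places the acyl group cis to the aryl. On setting C4 relative to C3 by mechanism it is better than the chosen plan, which depends on a later face-selective epoxidation.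
- Against it: C4 ends with acetyl, not hydroxyl, so a Baeyer–Villiger oxidation and ester cleavage are needed on the hindered ketone A2 beside two electron-rich rings. SnCl4 endangers the silyl ethers and the electron-rich benzylic positions (Friedel–Crafts closure, ionisation at C2). The absolute sense rests on a tertiary carbinol whose methyl and tin-bound oxygen compete for the equatorial site (A1 is drawn for equatorial methyl). A1 also needs its own asymmetric synthesis with a defined (E)-alkene.
- Comparison: structurally it gives more of the core per step but with the wrong atom on C4. Mechanistically it is cationic and strongly Lewis acidic, where the chosen radical closure is neutral. In step count it is not shorter, since the route to A1 and the two steps from acetyl to hydroxyl offset the gain.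

Alternative 2: The cut is the bond from C4 to the ring A benzylic carbon, with that carbon tied to the C3 arm as a benzyl ether, back to the 4-oxotetrahydrofuran A3. Forward, the excited C4 ketone abstracts the benzylic ether hydrogen and the 1,5-biradical closes to the 1-hydroxy-furofuran A4. Hydrogenolysis of the ring A benzylic C–O bond then gives the C4 benzyl group and the C3 hydroxymethyl.
- In its favour: the cis ring fusion forces the new C4–C bond cis to the C3 arm, so the hydroxyl must be trans to it. On the C4 configuration this is better than the chosen plan. The tether becomes the CH2OH group without a separate step. In taking its stereocontrol from C3 it is the equal of the chosen plan.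
- Against it: α-cleavage of the α-alkoxy ketone and light absorption by three arenes threaten the photochemical step. C3 is α to the ketone in A3 and can epimerise, although trans is the stable isomer. The hydrogenolysis must distinguish two benzylic C–O bonds, which is why ring B is a mesylate. That mesylate later needs strong base to remove, while the ring A phenol freed by the same hydrogenolysis must be protected again.
- Comparison: the C4 centre is more secure, but the photochemical step is less predictable than the radical closure, and the extra protecting-group steps make the sequence about two or three steps longer.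

Alternative 3: The cut is O1–C2, back to the acyclic triol A5 with a free ring B phenol. Forward, DDQ oxidises the 4-hydroxy-3-methoxybenzyl group of A5 to the quinone methide level and the C5 hydroxyl adds to the benzylic carbon, giving A6.
- In its favour: it is biomimetic and leaves the ring B phenol free, which is what the side-chain attachment needs, so on the phenol release it is better than the chosen plan. The five-membered closure is favoured over the four-membered alternatives open to the other two hydroxyls. C2 should form trans to C3, so on the C2/C3 relation it is the equal of the chosen plan, and it needs no resolution for C2.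
- Against it: the stereochemical problem moves to A5, where the adjacent C3 and quaternary C4 centres must be set in an open chain. DDQ can also attack the benzylic CH2 of the dialkoxy ring A and can oxidise A6 again at C2.
- Comparison: the end of the route from A6 is shorter by one deprotection, but the route to A5 is expected to be longer and less controlled than the ring-based setting of C3 and C4.

Key step: step 7

Remark: 13 is drawn as the (Z)-benzylidene isomer (an (E) isomer would converge at step 10), and metal alkoxides that are only protonated in the work-up are not numbered, except the titanium species 12.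

## Steps

Step 1
Reactants: 1 4-(benzyloxy)-3-methoxybenzaldehyde; 2 vinylmagnesium bromide
Product: 3 rac-1-[4-(benzyloxy)-3-methoxyphenyl]prop-2-en-1-ol
Conditions: THF, −78 to 0 °C; then sat. aq. NH4Cl
Reagents that add atoms: none
Why: 1,2-addition of the Grignard reagent to the aldehyde; no stereocontrol is wanted because the racemate is resolved in step 2, and the aryl benzyl ether is inert.

Step 2
Reactants: 3 rac-1-[4-(benzyloxy)-3-methoxyphenyl]prop-2-en-1-ol
Product: 4 (R)-[4-(benzyloxy)-3-methoxyphenyl][(2S)-oxiran-2-yl]methanol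
Conditions: Ti(OiPr)4 (0.15 equiv), D-(−)-diisopropyl tartrate (0.2 equiv), tBuOOH (0.45 equiv), 4 Å MS, CH2Cl2, −20 °C
Reagents that add atoms: tert-butyl hydroperoxide CC(C)(C)OO
Why: Sharpless kinetic resolution–epoxidation: with the D-(−)-tartrate the (S)-enantiomer of 3 should be the fast-reacting one and give the erythro epoxy alcohol, so the carbinol centre (later C2) is set by enantiomer selection and the epoxide centre by the catalyst, while (R)-3 stays behind. Only the carbinol centre matters later, since step 7 erases the epoxide centre; substoichiometric peroxide keeps the enantiomeric purity of 4 high, and any material of the wrong series becomes a separable diastereomer after step 14.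

Step 3
Reactants: 5 4-bromo-2-methoxyphenol
Product: 6 (4-bromo-2-methoxyphenoxy)tri(propan-2-yl)silane
Conditions: TIPSCl, imidazole, DMF, rt
Reagents that add atoms: chlorotri(propan-2-yl)silane CC(C)[Si](Cl)(C(C)C)C(C)C
Why: Silylation of the phenol; the triisopropylsilyl ether should survive base, hydride and palladium and is removed by fluoride at the end.

Step 4
Reactants: 6 (4-bromo-2-methoxyphenoxy)tri(propan-2-yl)silane; 7 prop-2-yn-1-ol
Product: 8 3-[3-methoxy-4-(triisopropylsilyloxy)phenyl]prop-2-yn-1-ol
Conditions: PdCl2(PPh3)2 (3 mol%), CuI (3 mol%), Et3N, 60 °C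
Reagents that add atoms: none
Why: Sonogashira coupling of the aryl bromide with the terminal alkyne; the free propargylic hydroxyl and the aryl silyl ether are tolerated, and heating compensates for the electron-rich bromide.

Step 5
Reactants: 8 3-[3-methoxy-4-(triisopropylsilyloxy)phenyl]prop-2-yn-1-ol
Product: 9 [4-(3-bromoprop-1-yn-1-yl)-2-methoxyphenoxy]tri(propan-2-yl)silane
Conditions: CBr4, PPh3, CH2Cl2, 0 °C
Reagents that add atoms: tetrabromomethane BrC(Br)(Br)Br
Why: Appel bromination of the primary propargylic alcohol under neutral conditions, which leaves the aryl silyl ether intact.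

Step 6
Reactants: 4 (R)-[4-(benzyloxy)-3-methoxyphenyl][(2S)-oxiran-2-yl]methanol; 9 [4-(3-bromoprop-1-yn-1-yl)-2-methoxyphenoxy]tri(propan-2-yl)silane
Product: 11 {2-methoxy-4-[3-({(R)-[4-(benzyloxy)-3-methoxyphenyl][(2S)-oxiran-2-yl]methyl}oxy)prop-1-yn-1-yl]phenoxy}tri(propan-2-yl)silane, via sodium alkoxide of the epoxy alcohol 10 (not isolated)
Conditions: NaH, THF, 0 °C; then 9, Bu4NI (cat.), 0 °C to rt
Reagents that add atoms: none
Why: Williamson ether synthesis by SN2 of the alkoxide 10 at the propargylic bromide; in aprotic THF at 0 °C alkylation should outpace Payne rearrangement, and the carbinol centre is not touched.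

Step 7
Reactants: 11 {2-methoxy-4-[3-({(R)-[4-(benzyloxy)-3-methoxyphenyl][(2S)-oxiran-2-yl]methyl}oxy)prop-1-yn-1-yl]phenoxy}tri(propan-2-yl)silane
Product: 13 [(2S,3R,4Z)-2-[4-(benzyloxy)-3-methoxyphenyl]-4-{[3-methoxy-4-(triisopropylsilyloxy)phenyl]methylidene}oxolan-3-yl]methanol, via bis-titanium alkoxide–alkenyl species 12 (not isolated)
Conditions: Cp2TiCl2 (2.5 equiv; Cp = cyclopentadienyl), Zn dust, THF, rt; green solution added dropwise to 11 in THF, rt; then 1 M HCl, 0 °C
Reagents that add atoms: none
Why: Cp2TiCl (trivalent titanium, made from Cp2TiCl2 and Zn) transfers one electron to the epoxide and cleaves the C–O bond at the more substituted carbon, giving the β-titanoxy secondary radical at C3 (Nugent–RajanBabu opening). The radical adds 5-exo-dig to the aryl alkyne and closes the ring O1–C2–C3–C4–C5 through the new C3–C4 bond; the exo mode is favoured by the three-atom tether and by the aryl group, which stabilises the exocyclic vinyl radical. That radical is reduced by a second Cp2TiCl to 12, and the acid work-up protonates both the alkenyl–titanium and the O–titanium bonds to give 13. The closest known reaction type is the titanocene-mediated cyclisation of epoxy propargyl ethers to 3-(hydroxymethyl)-4-alkylidene tetrahydrofurans. The new stereocentre C3 is controlled by C2: the epoxide centre is planar in the radical, and in the envelope-like transition state the aryl group on C2 takes a pseudo-equatorial position, so the CH2O–titanium arm ends up trans to it. The step needs cyclisation to outrun trapping of the C3 radical by Cp2TiCl, which would lead to deoxygenation; slow addition of the reagent to the substrate keeps the reagent concentration low. The benzyl ether, the silyl ether and the benzylic C2–O bond are not reduced under these conditions, and the benzylidene geometry does not matter because that carbon becomes CH2 in step 10.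

Step 8
Reactants: 13 [(2S,3R,4Z)-2-[4-(benzyloxy)-3-methoxyphenyl]-4-{[3-methoxy-4-(triisopropylsilyloxy)phenyl]methylidene}oxolan-3-yl]methanol
Product: 14 tert-butyl{[(2S,3R,4Z)-2-[4-(benzyloxy)-3-methoxyphenyl]-4-{[3-methoxy-4-(triisopropylsilyloxy)phenyl]methylidene}oxolan-3-yl]methoxy}diphenylsilane
Conditions: TBDPSCl, imidazole, DMF, rt
Reagents that add atoms: tert-butyl(chloro)diphenylsilane CC(C)(C)[Si](Cl)(c1ccccc1)c1ccccc1
Why: Silylation of the primary alcohol; the bulky group shields the alkene face on the side of the C3 arm and removes any hydrogen-bond direction of the oxidant in step 9.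

Step 9
Reactants: 14 tert-butyl{[(2S,3R,4Z)-2-[4-(benzyloxy)-3-methoxyphenyl]-4-{[3-methoxy-4-(triisopropylsilyloxy)phenyl]methylidene}oxolan-3-yl]methoxy}diphenylsilane
Product: 15 (2R,3S,6S,7R)-6-[4-(benzyloxy)-3-methoxyphenyl]-7-{[tert-butyl(diphenyl)silyl]oxymethyl}-2-[3-methoxy-4-(triisopropylsilyloxy)phenyl]-1,5-dioxaspiro[2.4]heptane (epoxide oxygen on the face of C4 syn to the C2 aryl)
Conditions: dimethyldioxirane (1.2 equiv, in acetone), CH2Cl2, −40 to −20 °C; concentrated cold and used crude
Reagents that add atoms: dimethyldioxirane CC1(C)OO1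
Why: Concerted electrophilic epoxidation of the electron-rich trisubstituted alkene; the oxidant should approach anti to the silyloxymethyl group on the adjacent C3, which places the oxygen on C4 cis to the C2 aryl (substrate control), and the exocyclic centre follows from the alkene geometry and is removed in step 10. The neutral, volatile reagent avoids the acid that would open this electron-rich benzylic epoxide.

Step 10
Reactants: 15 (2R,3S,6S,7R)-6-[4-(benzyloxy)-3-methoxyphenyl]-7-{[tert-butyl(diphenyl)silyl]oxymethyl}-2-[3-methoxy-4-(triisopropylsilyloxy)phenyl]-1,5-dioxaspiro[2.4]heptane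
Product: 16 (2S,3R,4S)-2-[4-(benzyloxy)-3-methoxyphenyl]-3-{[tert-butyl(diphenyl)silyl]oxymethyl}-4-{[3-methoxy-4-(triisopropylsilyloxy)phenyl]methyl}oxolan-4-ol
Conditions: LiBHEt3 (3 equiv), THF, 0 °C to rt; then H2O
Reagents that add atoms: none
Why: SN2 hydride opening of the epoxide at the benzylic, less substituted carbon; the C4–O bond is not broken, so C4 keeps the configuration set in step 9, and the ethers are inert to the hydride.

Step 11
Reactants: 16 (2S,3R,4S)-2-[4-(benzyloxy)-3-methoxyphenyl]-3-{[tert-butyl(diphenyl)silyl]oxymethyl}-4-{[3-methoxy-4-(triisopropylsilyloxy)phenyl]methyl}oxolan-4-ol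
Product: 17 (2S,3R,4S)-2-[4-(benzyloxy)-3-methoxyphenyl]-3-{[tert-butyl(diphenyl)silyl]oxymethyl}-4-{[3-methoxy-4-(triisopropylsilyloxy)phenyl]methyl}-4-(triethylsilyloxy)oxolane
Conditions: TESOTf, 2,6-lutidine, CH2Cl2, −78 to 0 °C
Reagents that add atoms: triethylsilyl trifluoromethanesulfonate CC[Si](CC)(CC)OS(=O)(=O)C(F)(F)F
Why: Silylation of the tertiary alcohol with a silyl triflate; the cap prevents the hydroxyl from consuming Bu2BOTf in step 16 and falls in the final fluoride step.

Step 12
Reactants: 17 (2S,3R,4S)-2-[4-(benzyloxy)-3-methoxyphenyl]-3-{[tert-butyl(diphenyl)silyl]oxymethyl}-4-{[3-methoxy-4-(triisopropylsilyloxy)phenyl]methyl}-4-(triethylsilyloxy)oxolane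
Product: 18 4-[(2S,3R,4S)-3-{[tert-butyl(diphenyl)silyl]oxymethyl}-4-{[3-methoxy-4-(triisopropylsilyloxy)phenyl]methyl}-4-(triethylsilyloxy)oxolan-2-yl]-2-methoxyphenol
Conditions: H2 (1 atm), 10% Pd/C, EtOAc, rt
Reagents that add atoms: none
Why: Hydrogenolysis of the only aryl benzyl ether; in neutral ethyl acetate the silyl ethers are inert and the C2–O1 benzylic ring bond should react much more slowly than the O-benzyl group.

Step 13
Reactants: 19 (4S)-4-benzyl-1,3-oxazolidin-2-one; 20 bromoacetyl bromide
Product: 22 (4S)-4-benzyl-3-(bromoacetyl)-1,3-oxazolidin-2-one, via N-lithio oxazolidinone 21 (not isolated)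
Conditions: n-BuLi (1.0 equiv), THF, −78 °C; then 20, −78 to 0 °C
Reagents that add atoms: none
Why: N-acylation of the lithiated oxazolidinone 21; the acyl bromide is far more electrophilic than the alkyl bromide, so substitution at carbonyl is selective at low temperature.

Step 14
Reactants: 18 4-[(2S,3R,4S)-3-{[tert-butyl(diphenyl)silyl]oxymethyl}-4-{[3-methoxy-4-(triisopropylsilyloxy)phenyl]methyl}-4-(triethylsilyloxy)oxolan-2-yl]-2-methoxyphenol; 22 (4S)-4-benzyl-3-(bromoacetyl)-1,3-oxazolidin-2-one
Product: 23 (4S)-4-benzyl-3-[(aryloxy)acetyl]-1,3-oxazolidin-2-one, in which aryloxy is the phenoxy residue of 18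
Conditions: K2CO3, acetone, rt
Reagents that add atoms: none
Why: Phenoxide alkylation (Williamson) at the activated primary α-bromo imide; the mild carbonate base in an aprotic solvent should spare the aryl silyl ether and the imide.

Step 15
Reactants: 24 4-hydroxy-3-methoxybenzaldehyde (vanillin)
Product: 25 3-methoxy-4-(triisopropylsilyloxy)benzaldehyde
Conditions: TIPSCl, imidazole, DMF, rt
Reagents that add atoms: chlorotri(propan-2-yl)silane CC(C)[Si](Cl)(C(C)C)C(C)C
Why: Silylation of the phenol, so that ring C carries the same fluoride-labile group as ring A.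

Step 16
Reactants: 23 (4S)-4-benzyl-3-[(aryloxy)acetyl]-1,3-oxazolidin-2-one; 25 3-methoxy-4-(triisopropylsilyloxy)benzaldehyde
Product: 27 (4S)-4-benzyl-3-[(2S,3R)-2-(aryloxy)-3-hydroxy-3-[3-methoxy-4-(triisopropylsilyloxy)phenyl]propanoyl]-1,3-oxazolidin-2-one (aryloxy as in 18), via Z-dibutylboron enolate 26 (not isolated)
Conditions: Bu2BOTf (1.15 equiv), iPr2NEt (1.3 equiv), CH2Cl2, −78 to 0 °C; then 25, −78 to 0 °C; pH 7 buffer, MeOH, H2O2, 0 °C
Reagents that add atoms: none
Why: Evans syn aldol of a glycolate imide: the Z enolate 26 reacts through a closed chair transition state in which the aldehyde approaches the enolate face away from the benzyl group of the auxiliary, which sets C8 and C7 together as the syn (threo) pair with the (2S,3R) configuration of the imide. The auxiliary dominates over the remote ring stereocentres, and the absence of free hydroxyl and of excess boron triflate keeps the reaction on the closed pathway.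

Step 17
Reactants: 27 (4S)-4-benzyl-3-[(2S,3R)-2-(aryloxy)-3-hydroxy-3-[3-methoxy-4-(triisopropylsilyloxy)phenyl]propanoyl]-1,3-oxazolidin-2-one
Product: 28 (1R,2R)-2-(aryloxy)-1-[3-methoxy-4-(triisopropylsilyloxy)phenyl]propane-1,3-diol (aryloxy as in 18)
Conditions: LiBH4, THF, MeOH (2 equiv), 0 °C
Reagents that add atoms: none
Why: Reductive cleavage of the N-acyl oxazolidinone to the primary alcohol C9 with release of the auxiliary; the descriptor at C8 changes from S to R only through the priority change, and the cold neutral-to-mildly basic conditions should not cause retro-aldol.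

Step 18
Reactants: 28 (1R,2R)-2-(aryloxy)-1-[3-methoxy-4-(triisopropylsilyloxy)phenyl]propane-1,3-diol
Product: 29 (3S,4R,5S)-5-(4-{[(1R,2R)-1,3-dihydroxy-1-(4-hydroxy-3-methoxyphenyl)propan-2-yl]oxy}-3-methoxyphenyl)-3-[(4-hydroxy-3-methoxyphenyl)methyl]-4-(hydroxymethyl)oxolan-3-ol
Conditions: TBAF, AcOH (1:1, excess), THF, 0 °C to rt
Reagents that add atoms: none
Why: Fluoride desilylation of the two aryl, the primary and the tertiary silyl ethers in one step; the acetic acid buffer keeps the phenoxides protonated so that no quinone methide forms at C7 or C2, and no stereocentre is touched.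

## Compound list

1 | 4-(benzyloxy)-3-methoxybenzaldehyde | COc1cc(C=O)ccc1OCc1ccccc1 | starting material
2 | vinylmagnesium bromide | C=C[Mg]Br | starting material
3 | rac-1-[4-(benzyloxy)-3-methoxyphenyl]prop-2-en-1-ol | C=CC(O)c1ccc(OCc2ccccc2)c(OC)c1 | intermediate
4 | (R)-[4-(benzyloxy)-3-methoxyphenyl][(2S)-oxiran-2-yl]methanol | O[C@H](c1ccc(OCc2ccccc2)c(OC)c1)[C@@H]1CO1 | intermediate
5 | 4-bromo-2-methoxyphenol | COc1cc(Br)ccc1O | starting material
6 | (4-bromo-2-methoxyphenoxy)tri(propan-2-yl)silane | COc1cc(Br)ccc1O[Si](C(C)C)(C(C)C)C(C)C | intermediate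
7 | prop-2-yn-1-ol (propargyl alcohol) | C#CCO | starting material
8 | 3-[3-methoxy-4-(triisopropylsilyloxy)phenyl]prop-2-yn-1-ol | COc1cc(C#CCO)ccc1O[Si](C(C)C)(C(C)C)C(C)C | intermediate
9 | [4-(3-bromoprop-1-yn-1-yl)-2-methoxyphenoxy]tri(propan-2-yl)silane | COc1cc(C#CCBr)ccc1O[Si](C(C)C)(C(C)C)C(C)C | intermediate
10 | sodium (R)-[4-(benzyloxy)-3-methoxyphenyl][(2S)-oxiran-2-yl]methanolate | [Na+].[O-][C@H](c1ccc(OCc2ccccc2)c(OC)c1)[C@@H]1CO1 | intermediate (not isolated)
11 | {2-methoxy-4-[3-({(R)-[4-(benzyloxy)-3-methoxyphenyl][(2S)-oxiran-2-yl]methyl}oxy)prop-1-yn-1-yl]phenoxy}tri(propan-2-yl)silane | COc1cc(C#CCO[C@H](c2ccc(OCc3ccccc3)c(OC)c2)[C@@H]2CO2)ccc1O[Si](C(C)C)(C(C)C)C(C)C | intermediate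
12 | chlorotitanocene alkoxide of 13 carrying a second chlorotitanocene unit on the exocyclic alkenyl carbon | COc1cc(/C(=C2\CO[C@H](c3ccc(OCc4ccccc4)c(OC)c3)[C@H]2CO[Ti](Cl)(C3C=CC=C3)C3C=CC=C3)[Ti](Cl)(C2C=CC=C2)C2C=CC=C2)ccc1O[Si](C(C)C)(C(C)C)C(C)C | intermediate (not isolated)
13 | [(2S,3R,4Z)-2-[4-(benzyloxy)-3-methoxyphenyl]-4-{[3-methoxy-4-(triisopropylsilyloxy)phenyl]methylidene}oxolan-3-yl]methanol | COc1cc(/C=C2\CO[C@H](c3ccc(OCc4ccccc4)c(OC)c3)[C@H]2CO)ccc1O[Si](C(C)C)(C(C)C)C(C)C | intermediate
14 | tert-butyl{[(2S,3R,4Z)-2-[4-(benzyloxy)-3-methoxyphenyl]-4-{[3-methoxy-4-(triisopropylsilyloxy)phenyl]methylidene}oxolan-3-yl]methoxy}diphenylsilane | COc1cc(/C=C2\CO[C@H](c3ccc(OCc4ccccc4)c(OC)c3)[C@H]2CO[Si](c2ccccc2)(c2ccccc2)C(C)(C)C)ccc1O[Si](C(C)C)(C(C)C)C(C)C | intermediate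
15 | (2R,3S,6S,7R)-6-[4-(benzyloxy)-3-methoxyphenyl]-7-{[tert-butyl(diphenyl)silyl]oxymethyl}-2-[3-methoxy-4-(triisopropylsilyloxy)phenyl]-1,5-dioxaspiro[2.4]heptane | COc1cc([C@H]3O[C@@]32CO[C@H](c4ccc(OCc5ccccc5)c(OC)c4)[C@H]2CO[Si](c2ccccc2)(c2ccccc2)C(C)(C)C)ccc1O[Si](C(C)C)(C(C)C)C(C)C | intermediate
16 | (2S,3R,4S)-2-[4-(benzyloxy)-3-methoxyphenyl]-3-{[tert-butyl(diphenyl)silyl]oxymethyl}-4-{[3-methoxy-4-(triisopropylsilyloxy)phenyl]methyl}oxolan-4-ol | COc1cc(C[C@@]2(O)CO[C@H](c3ccc(OCc4ccccc4)c(OC)c3)[C@H]2CO[Si](c2ccccc2)(c2ccccc2)C(C)(C)C)ccc1O[Si](C(C)C)(C(C)C)C(C)C | intermediate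
17 | (2S,3R,4S)-2-[4-(benzyloxy)-3-methoxyphenyl]-3-{[tert-butyl(diphenyl)silyl]oxymethyl}-4-{[3-methoxy-4-(triisopropylsilyloxy)phenyl]methyl}-4-(triethylsilyloxy)oxolane | COc1cc(C[C@@]2(O[Si](CC)(CC)CC)CO[C@H](c3ccc(OCc4ccccc4)c(OC)c3)[C@H]2CO[Si](c2ccccc2)(c2ccccc2)C(C)(C)C)ccc1O[Si](C(C)C)(C(C)C)C(C)C | intermediate
18 | 4-[(2S,3R,4S)-3-{[tert-butyl(diphenyl)silyl]oxymethyl}-4-{[3-methoxy-4-(triisopropylsilyloxy)phenyl]methyl}-4-(triethylsilyloxy)oxolan-2-yl]-2-methoxyphenol | COc1cc(C[C@@]2(O[Si](CC)(CC)CC)CO[C@H](c3ccc(O)c(OC)c3)[C@H]2CO[Si](c2ccccc2)(c2ccccc2)C(C)(C)C)ccc1O[Si](C(C)C)(C(C)C)C(C)C | intermediate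
19 | (4S)-4-benzyl-1,3-oxazolidin-2-one | O=C1N[C@@H](Cc2ccccc2)CO1 | starting material
20 | bromoacetyl bromide | BrCC(Br)=O | starting material
21 | lithium salt of (4S)-4-benzyl-1,3-oxazolidin-2-one (N-lithio) | [Li+].O=C1[N-][C@@H](Cc2ccccc2)CO1 | intermediate (not isolated)
22 | (4S)-4-benzyl-3-(bromoacetyl)-1,3-oxazolidin-2-one | O=C(CBr)N1[C@@H](Cc2ccccc2)COC1=O | intermediate
23 | (4S)-4-benzyl-3-[(aryloxy)acetyl]-1,3-oxazolidin-2-one, aryloxy = phenoxy residue of 18 | COc1cc(C[C@@]2(O[Si](CC)(CC)CC)CO[C@H](c3ccc(OCC(=O)N4[C@@H](Cc5ccccc5)COC4=O)c(OC)c3)[C@H]2CO[Si](c2ccccc2)(c2ccccc2)C(C)(C)C)ccc1O[Si](C(C)C)(C(C)C)C(C)C | intermediate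
24 | 4-hydroxy-3-methoxybenzaldehyde (vanillin) | COc1cc(C=O)ccc1O | starting material
25 | 3-methoxy-4-(triisopropylsilyloxy)benzaldehyde | COc1cc(C=O)ccc1O[Si](C(C)C)(C(C)C)C(C)C | intermediate
26 | (Z)-dibutylboron enolate of 23 | COc1cc(C[C@@]2(O[Si](CC)(CC)CC)CO[C@H](c3ccc(O/C=C(\OB(CCCC)CCCC)N4[C@@H](Cc5ccccc5)COC4=O)c(OC)c3)[C@H]2CO[Si](c2ccccc2)(c2ccccc2)C(C)(C)C)ccc1O[Si](C(C)C)(C(C)C)C(C)C | intermediate (not isolated)
27 | (4S)-4-benzyl-3-[(2S,3R)-2-(aryloxy)-3-hydroxy-3-[3-methoxy-4-(triisopropylsilyloxy)phenyl]propanoyl]-1,3-oxazolidin-2-one, aryloxy as in 18 | COc1cc(C[C@@]2(O[Si](CC)(CC)CC)CO[C@H](c3ccc(O[C@@H]([C@H](O)c6ccc(O[Si](C(C)C)(C(C)C)C(C)C)c(OC)c6)C(=O)N4[C@@H](Cc5ccccc5)COC4=O)c(OC)c3)[C@H]2CO[Si](c2ccccc2)(c2ccccc2)C(C)(C)C)ccc1O[Si](C(C)C)(C(C)C)C(C)C | intermediate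
28 | (1R,2R)-2-(aryloxy)-1-[3-methoxy-4-(triisopropylsilyloxy)phenyl]propane-1,3-diol, aryloxy as in 18 | COc1cc(C[C@@]2(O[Si](CC)(CC)CC)CO[C@H](c3ccc(O[C@H](CO)[C@H](O)c6ccc(O[Si](C(C)C)(C(C)C)C(C)C)c(OC)c6)c(OC)c3)[C@H]2CO[Si](c2ccccc2)(c2ccccc2)C(C)(C)C)ccc1O[Si](C(C)C)(C(C)C)C(C)C | intermediate
29 | (3S,4R,5S)-5-(4-{[(1R,2R)-1,3-dihydroxy-1-(4-hydroxy-3-methoxyphenyl)propan-2-yl]oxy}-3-methoxyphenyl)-3-[(4-hydroxy-3-methoxyphenyl)methyl]-4-(hydroxymethyl)oxolan-3-ol | COc1cc(C[C@@]2(O)CO[C@H](c3ccc(O[C@H](CO)[C@H](O)c4ccc(O)c(OC)c4)c(OC)c3)[C@H]2CO)ccc1O | target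

## Step count and least certain steps

Total: 18 steps. Longest linear sequence: 14 steps from 5 (steps 3, 4, 5, 6, 7, 8, 9, 10, 11, 12, 14, 16, 17, 18).

Step 7 (key step). Most likely failure: the C3 radical is trapped by the titanium reagent and deoxygenated before it adds to the internal, aryl-substituted alkyne, which is a slower acceptor than a terminal alkyne; a second risk is modest trans selectivity at C3. Fallback: set out from 4 and bring in the aryl group after ring closure. Alkylation of 4 with propargyl bromide (NaH, THF) would give the terminal-alkyne ether F1, whose Cp2TiCl cyclisation would give the 4-methylidene alcohol F2. Silylation (TBDPSCl) would give the silyl ether F3, and dimethyldioxirane anti to the C3 arm would give the non-benzylic spiro-epoxide F4. Copper-catalysed opening (CuI) at its CH2 carbon by the aryl Grignard reagent F5 (from 6 and Mg) would give 16, where the route is rejoined; steps 9 and 10 are then not needed.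

Step 9. Most likely failure: poor facial selectivity, because the pseudo-equatorial C3 arm lies close to the alkene plane, and acid-induced opening or rearrangement of the electron-rich benzylic epoxide during handling. Fallback: from 14, use a diol in place of the epoxide. Dihydroxylation with OsO4 (cat.) and NMO, where the bulkier oxidant should respond more strongly to the shielding and a cinchona alkaloid ligand can reinforce the facial sense, would give the diol F6. Thiocarbonyldiimidazole would give the cyclic thionocarbonate F7. Bu3SnH/AIBN would cleave the benzylic C–O bond through the benzylic radical (Barton–McCombie type), and mild hydrolysis of the remaining thiocarbonate would release 16.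

Step 2. Most likely failure: titanium-promoted opening or ionisation of the electron-rich benzylic epoxy alcohol, and incomplete discrimination of the enantiomers. Fallback: from 3, resolve with an enzyme and epoxidise later. Candida antarctica lipase B with vinyl acetate should acetylate the (R)-alcohol to the acetate F9 and leave the (S)-alcohol F8. NaH and 9 would convert F8 into the allyl propargyl ether F10. Buffered mCPBA would epoxidise the terminal alkene with no need for diastereocontrol, giving 11 together with its epoxide epimer F11, and both converge on 13 in step 7.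

Step 14. Most likely failure: attack of the phenoxide at the imide carbonyl (loss of the auxiliary) in competition with substitution at CH2Br, or silyl scrambling of the aryl silyl ether under base. Fallback: from 18, build the imide by acylation. K2CO3 and allyl bromoacetate would give the allyl ester F12; Pd(PPh3)4 and morpholine would free the acid F13 under neutral conditions; pivaloyl chloride/Et3N followed by 19 and LiCl would attach the auxiliary and give 23.

Step 16. Most likely failure: slow addition to the electron-rich aldehyde and leakage through an open transition state, which erodes the syn selectivity at C7. Fallback: correct C7 afterwards. The mixture of 28 and its C7 epimer F14 obtained after step 17 would be silylated at the primary hydroxyl (TBSCl, imidazole) to the erythro silyl ether F15 and the threo silyl ether F16. Both would be oxidised (Dess–Martin periodinane) to the single ketone F17. Reduction with LiBH(s-Bu)3 at −78 °C under Felkin–Anh control (aryloxy group anti to the incoming hydride, no chelation) should return the threo silyl ether F16, which enters step 18 and gives 29.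

## Further compounds

F1 | step 7 | (2S)-2-{(R)-[4-(benzyloxy)-3-methoxyphenyl](prop-2-yn-1-yloxy)methyl}oxirane | C#CCO[C@H](c1ccc(OCc2ccccc2)c(OC)c1)[C@@H]1CO1
F2 | step 7 | [(2S,3R)-2-[4-(benzyloxy)-3-methoxyphenyl]-4-methylideneoxolan-3-yl]methanol | C=C1CO[C@H](c2ccc(OCc3ccccc3)c(OC)c2)[C@H]1CO
F3 | step 7 | tert-butyl{[(2S,3R)-2-[4-(benzyloxy)-3-methoxyphenyl]-4-methylideneoxolan-3-yl]methoxy}diphenylsilane | C=C1CO[C@H](c2ccc(OCc3ccccc3)c(OC)c2)[C@H]1CO[Si](c1ccccc1)(c1ccccc1)C(C)(C)C
F4 | step 7 | 6-[4-(benzyloxy)-3-methoxyphenyl]-7-{[tert-butyl(diphenyl)silyl]oxymethyl}-1,5-dioxaspiro[2.4]heptane, epoxide oxygen on the face of the spiro carbon syn to the aryl group, (6S,7R) | C1O[C@@]12CO[C@H](c3ccc(OCc4ccccc4)c(OC)c3)[C@H]2CO[Si](c2ccccc2)(c2ccccc2)C(C)(C)C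
F5 | step 7 | [3-methoxy-4-(triisopropylsilyloxy)phenyl]magnesium bromide | COc1cc([Mg]Br)ccc1O[Si](C(C)C)(C(C)C)C(C)C
F6 | step 9 | (2S,3R,4S)-2-[4-(benzyloxy)-3-methoxyphenyl]-3-{[tert-butyl(diphenyl)silyl]oxymethyl}-4-{(R)-hydroxy[3-methoxy-4-(triisopropylsilyloxy)phenyl]methyl}oxolan-4-ol | COc1cc([C@@H](O)[C@@]2(O)CO[C@H](c3ccc(OCc4ccccc4)c(OC)c3)[C@H]2CO[Si](c2ccccc2)(c2ccccc2)C(C)(C)C)ccc1O[Si](C(C)C)(C(C)C)C(C)C
F7 | step 9 | cyclic thionocarbonate of diol F6 (spiro 1,3-dioxolane-2-thione on C4 and the benzylic carbon) | COc1cc([C@H]3OC(=S)O[C@@]32CO[C@H](c4ccc(OCc5ccccc5)c(OC)c4)[C@H]2CO[Si](c2ccccc2)(c2ccccc2)C(C)(C)C)ccc1O[Si](C(C)C)(C(C)C)C(C)C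
F8 | step 2 | (S)-1-[4-(benzyloxy)-3-methoxyphenyl]prop-2-en-1-ol | C=C[C@H](O)c1ccc(OCc2ccccc2)c(OC)c1
F9 | step 2 | (R)-1-[4-(benzyloxy)-3-methoxyphenyl]prop-2-en-1-yl acetate | C=C[C@@H](OC(C)=O)c1ccc(OCc2ccccc2)c(OC)c1
F10 | step 2 | {4-[3-({(S)-1-[4-(benzyloxy)-3-methoxyphenyl]prop-2-en-1-yl}oxy)prop-1-yn-1-yl]-2-methoxyphenoxy}tri(propan-2-yl)silane | C=C[C@H](OCC#Cc1ccc(O[Si](C(C)C)(C(C)C)C(C)C)c(OC)c1)c1ccc(OCc2ccccc2)c(OC)c1
F11 | step 2 | epoxide epimer of 11: {2-methoxy-4-[3-({(R)-[4-(benzyloxy)-3-methoxyphenyl][(2R)-oxiran-2-yl]methyl}oxy)prop-1-yn-1-yl]phenoxy}tri(propan-2-yl)silane | COc1cc(C#CCO[C@H](c2ccc(OCc3ccccc3)c(OC)c2)[C@H]2CO2)ccc1O[Si](C(C)C)(C(C)C)C(C)C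
F12 | step 14 | prop-2-en-1-yl (aryloxy)acetate, aryloxy = phenoxy residue of 18 | COc1cc(C[C@@]2(O[Si](CC)(CC)CC)CO[C@H](c3ccc(OCC(=O)OCC=C)c(OC)c3)[C@H]2CO[Si](c2ccccc2)(c2ccccc2)C(C)(C)C)ccc1O[Si](C(C)C)(C(C)C)C(C)C
F13 | step 14 | (aryloxy)acetic acid, aryloxy = phenoxy residue of 18 | COc1cc(C[C@@]2(O[Si](CC)(CC)CC)CO[C@H](c3ccc(OCC(=O)O)c(OC)c3)[C@H]2CO[Si](c2ccccc2)(c2ccccc2)C(C)(C)C)ccc1O[Si](C(C)C)(C(C)C)C(C)C
F14 | step 16 | C7 epimer of 28: (1S,2R)-2-(aryloxy)-1-[3-methoxy-4-(triisopropylsilyloxy)phenyl]propane-1,3-diol, aryloxy as in 18 | COc1cc(C[C@@]2(O[Si](CC)(CC)CC)CO[C@H](c3ccc(O[C@H](CO)[C@@H](O)c6ccc(O[Si](C(C)C)(C(C)C)C(C)C)c(OC)c6)c(OC)c3)[C@H]2CO[Si](c2ccccc2)(c2ccccc2)C(C)(C)C)ccc1O[Si](C(C)C)(C(C)C)C(C)C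
F15 | step 16 | 3-O-(tert-butyldimethylsilyl) ether of F14 (erythro) | COc1cc(C[C@@]2(O[Si](CC)(CC)CC)CO[C@H](c3ccc(O[C@H](CO[Si](C)(C)C(C)(C)C)[C@@H](O)c6ccc(O[Si](C(C)C)(C(C)C)C(C)C)c(OC)c6)c(OC)c3)[C@H]2CO[Si](c2ccccc2)(c2ccccc2)C(C)(C)C)ccc1O[Si](C(C)C)(C(C)C)C(C)C
F16 | step 16 | 3-O-(tert-butyldimethylsilyl) ether of 28 (threo) | COc1cc(C[C@@]2(O[Si](CC)(CC)CC)CO[C@H](c3ccc(O[C@H](CO[Si](C)(C)C(C)(C)C)[C@H](O)c6ccc(O[Si](C(C)C)(C(C)C)C(C)C)c(OC)c6)c(OC)c3)[C@H]2CO[Si](c2ccccc2)(c2ccccc2)C(C)(C)C)ccc1O[Si](C(C)C)(C(C)C)C(C)C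
F17 | step 16 | 2-(aryloxy)-3-(tert-butyldimethylsilyloxy)-1-[3-methoxy-4-(triisopropylsilyloxy)phenyl]propan-1-one, aryloxy as in 18, C2 configured as in 28 | COc1cc(C[C@@]2(O[Si](CC)(CC)CC)CO[C@H](c3ccc(O[C@H](CO[Si](C)(C)C(C)(C)C)C(=O)c6ccc(O[Si](C(C)C)(C(C)C)C(C)C)c(OC)c6)c(OC)c3)[C@H]2CO[Si](c2ccccc2)(c2ccccc2)C(C)(C)C)ccc1O[Si](C(C)C)(C(C)C)C(C)C
A1 | alternative 1 | 2-[3-methoxy-4-(triisopropylsilyloxy)phenyl]-4-methyl-4-[(E)-alkenyl]-1,3-dioxolane, alkenyl = 1-[4-(benzyloxy)-3-methoxyphenyl]-4-[tert-butyl(diphenyl)silyloxy]but-2-en-2-yl, (4S), either acetal epimer | C[C@@]1(COC(O1)c2ccc(O[Si](C(C)C)(C(C)C)C(C)C)c(OC)c2)/C(Cc3ccc(OCc4ccccc4)c(OC)c3)=C/CO[Si](c5ccccc5)(c6ccccc6)C(C)(C)C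
A2 | alternative 1 | 4-acetyl-2-aryl-4-benzyl-3-(silyloxymethyl)tetrahydrofuran (ring B as triisopropylsilyl ether, ring A as benzyl ether, acetyl cis to the C2 aryl) | COc1cc(C[C@@]2(C(C)=O)CO[C@H](c3ccc(O[Si](C(C)C)(C(C)C)C(C)C)c(OC)c3)[C@H]2CO[Si](c4ccccc4)(c5ccccc5)C(C)(C)C)ccc1OCc1ccccc1
A3 | alternative 2 | 2-aryl-3-[(arylmethoxy)methyl]-4-oxotetrahydrofuran, target numbering (2S,3R), ring B as mesylate, ring A as benzyl ether | O=C1CO[C@H](c2ccc(OS(C)(=O)=O)c(OC)c2)[C@H]1COCc1ccc(OCc2ccccc2)c(OC)c1
A4 | alternative 2 | cis-fused 1-hydroxy-2,6-diaryl-3,7-dioxabicyclo[3.3.0]octane | COc1cc([C@@H]3[C@@]2(O)CO[C@H](c4ccc(OS(C)(=O)=O)c(OC)c4)[C@H]2CO3)ccc1OCc1ccccc1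
A5 | alternative 3 | (2S,3S)-2-[4-(benzyloxy)-3-methoxybenzyl]-3-(4-hydroxy-3-methoxybenzyl)butane-1,2,4-triol | COc1cc(C[C@@](O)(CO)[C@H](CO)Cc2ccc(O)c(OC)c2)ccc1OCc1ccccc1
A6 | alternative 3 | (3S,4R,5S)-3-[4-(benzyloxy)-3-methoxybenzyl]-5-(4-hydroxy-3-methoxyphenyl)-4-(hydroxymethyl)oxolan-3-ol | COc1cc(C[C@@]2(O)CO[C@H](c3ccc(O)c(OC)c3)[C@H]2CO)ccc1OCc1ccccc1
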